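The C4 (ring C)–C6 (ring D) bond is cut last, as in the presumed biosynthesis, to two 7,8-dioxygenated 2,3-cis-flavan-3,4-diols (rings A/C/B with the 3,4-dihydroxyphenyl group, rings D/F/E with the 4-hydroxyphenyl group). The pyran ring of each is cut across O1–C2 and C4a–C4: O1–C8a–C4a of ring A is the oxygen and free ortho carbon of a pyrogallol-derived phenol, and C4–C3–C2, oxygenated at C3 and C4 and arylated at C2, is an enantiopure cis-3-aryl-2,3-epoxy aldehyde. The key step joins them in one operation: titanium phenolate ortho-hydroxyalkylation (C4a–C4), then 6-endo epoxide opening with inversion at benzylic C2 (O1–C2). The C4 oxygen it installs later leaves for the interflavan bond.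

Key step: step 6

Remark: the aldehyde addition is assumed to follow the non-chelated Felkin–Anh sense that is usual for cis-epoxy aldehydes; the C4 configuration drawn for 8, 9, 15 and 16 rests on this. Compounds 8 and 15 are drawn as open tri(propan-2-yloxy)titanium alkoxides, although a cyclic titanate that also binds the phenol oxygen may be the species in the flask.

Step 1
Reactants: 1 pyrogallol (benzene-1,2,3-triol)
Product: 2 2,2-diphenyl-1,3-benzodioxol-4-ol
Conditions: Ph2CCl2 (1.1 equiv), neat, 170 °C, 20 min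
Reagents that add atoms: dichlorodiphenylmethane, ClC(Cl)(c1ccccc1)c1ccccc1
Why: Ketalization of a vicinal diphenol with a gem-dichloride; by symmetry only one five-membered mono-ketal can form, and it leaves the terminal OH with one free ortho position.

Step 2
Reactants: 3 3,4-bis(benzyloxy)benzaldehyde
Product: 4 methyl (2Z)-3-[3,4-bis(benzyloxy)phenyl]prop-2-enoate
Conditions: (CF3CH2O)2P(O)CH2CO2Me, KN(SiMe3)2, 18-crown-6, THF, −78 °C
Reagents that add atoms: methyl 2-[bis(2,2,2-trifluoroethoxy)phosphoryl]acetate, COC(=O)CP(=O)(OCC(F)(F)F)OCC(F)(F)F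
Why: Still–Gennari olefination, in which the electron-poor phosphonate under dissociating conditions should collapse kinetically to the Z-enoate.

Step 3
Reactants: 4 methyl (2Z)-3-[3,4-bis(benzyloxy)phenyl]prop-2-enoate
Product: 5 methyl (2S,3S)-3-[3,4-bis(benzyloxy)phenyl]oxirane-2-carboxylate (cis)
Conditions: (S,S)-[N,N'-bis(3,5-di-tert-butylsalicylidene)-1,2-cyclohexanediaminato]manganese chloride (5 mol %), 4-phenylpyridine N-oxide (25 mol %), aq. NaOCl (pH 11.3), CH2Cl2, 4 °C
Reagents that add atoms: sodium hypochlorite, [Na+].[O-]Cl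
Why: Jacobsen epoxidation of a cis-cinnamate, in which the (S,S)-salen complex of trivalent manganese should deliver oxygen to one face of the Z-alkene and so set both stereocenters of the (2S,3S)-cis-glycidate, the N-oxide limiting leakage to the trans-epoxide.

Step 4
Reactants: 5 methyl (2S,3S)-3-[3,4-bis(benzyloxy)phenyl]oxirane-2-carboxylate
Product: 6 (2S,3S)-3-[3,4-bis(benzyloxy)phenyl]oxirane-2-carbaldehyde (cis)
Conditions: iBu2AlH (1.05 equiv), CH2Cl2, −78 °C; MeOH, then aq. KNaC4H4O6; used crude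
Reagents that add atoms: none
Why: Partial reduction of an alpha-oxygenated ester, which should stop at the aluminium hemiacetal at −78 °C and give the aldehyde on work-up without touching the epoxide or its configuration.

Step 5
Reactants: 2 2,2-diphenyl-1,3-benzodioxol-4-ol
Product: 7 (2,2-diphenyl-1,3-benzodioxol-4-yloxy)tri(propan-2-yloxy)titanium
Conditions: Ti(OiPr)4 (1.0 equiv), toluene, rt, 1 h; iPrOH stripped with toluene under reduced pressure; kept as a toluene stock solution under Ar for steps 6 and 11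
Reagents that add atoms: titanium tetraisopropoxide, CC(C)O[Ti](OC(C)C)(OC(C)C)OC(C)C
Why: Alcoholysis (ligand exchange) of a titanium alkoxide by the more acidic phenol, held at the mono(aryloxide) by the stoichiometry and driven by removal of propan-2-ol; no stereocenter is involved.

Step 6
Reactants: 7 (2,2-diphenyl-1,3-benzodioxol-4-yloxy)tri(propan-2-yloxy)titanium; 6 (2S,3S)-3-[3,4-bis(benzyloxy)phenyl]oxirane-2-carbaldehyde
Product: 9 (2R,3R,4R)-2-[3,4-bis(benzyloxy)phenyl]-7,8-(diphenylmethylenedioxy)chromane-3,4-diol, via titanium alkoxide of the epoxy alcohol 8 (not isolated)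
Conditions: 7 (1.1 equiv, toluene stock solution), 6, toluene, −20 °C to rt, then 45 °C; aq. KNaC4H4O6
Reagents that add atoms: none
Why: Proposed new method: the aryloxytitanium triisopropoxide 7 binds the aldehyde of 6 and delivers its ortho carbon (the future C4a, para to the C7 oxygen) through a six-membered cyclic transition state, which forms C4a–C4 and, after rearomatization, gives the titanium alkoxide 8; the metal then holds the C4 oxygen, activates the adjacent epoxide, and the ring A oxygen opens it at the distal, benzylic carbon C2 to form O1–C2. The closest known reactions are the ortho-specific hydroxyalkylation of metal phenolates with chiral alpha-oxygenated aldehydes, the Ti(OiPr)4-mediated opening of 2,3-epoxy alcohols at C3, and the acid-mediated cyclization of ortho-(epoxyalkyl)phenols to flavan-3-ols; their merger on an epoxy aldehyde is the new element. Ring C closes by a 6-endo-tet epoxide opening, the 5-exo alternative being attack at C3. C3 is carried over unchanged from the epoxide, C2 is set by inversion at the benzylic epoxide carbon so that the cis-epoxide gives the 2,3-cis arrangement, and C4 is set by Felkin–Anh addition anti to the epoxide C–O bond to give the 3,4-cis diol, although this center is reset in steps 7 and 12. The step needs ortho-C attack over O- or para-alkylation, which the phenolate template secures, and opening at C2 with SN2 character, which the benzylic position, the titanium chelate and the non-polar medium should secure.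

Step 7
Reactants: 9 (2R,3R,4R)-2-[3,4-bis(benzyloxy)phenyl]-7,8-(diphenylmethylenedioxy)chromane-3,4-diol
Product: 10 (2R,3S,4S)-4-(benzylsulfanyl)-2-[3,4-bis(benzyloxy)phenyl]-7,8-(diphenylmethylenedioxy)chroman-3-ol (4β-sulfide, 3,4-trans)
Conditions: BnSH (3 equiv), BF3·OEt2 (0.3 equiv), CH2Cl2, −40 °C
Reagents that add atoms: benzyl mercaptan (phenylmethanethiol), SCc1ccccc1
Why: SN1 thiolysis of the benzylic C4–OH (cation stabilized by O1 and the C7 oxygen), in which the thiol should add trans to the axial C3–OH and give a sulfide that a thiophile can address selectively.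

Step 8
Reactants: 11 4-(benzyloxy)benzaldehyde
Product: 12 methyl (2Z)-3-[4-(benzyloxy)phenyl]prop-2-enoate
Conditions: (CF3CH2O)2P(O)CH2CO2Me, KN(SiMe3)2, 18-crown-6, THF, −78 °C
Reagents that add atoms: methyl 2-[bis(2,2,2-trifluoroethoxy)phosphoryl]acetate, COC(=O)CP(=O)(OCC(F)(F)F)OCC(F)(F)F
Why: Still–Gennari olefination, Z-selective for the same reason as in step 2.

Step 9
Reactants: 12 methyl (2Z)-3-[4-(benzyloxy)phenyl]prop-2-enoate
Product: 13 methyl (2S,3S)-3-[4-(benzyloxy)phenyl]oxirane-2-carboxylate (cis)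
Conditions: (S,S)-[N,N'-bis(3,5-di-tert-butylsalicylidene)-1,2-cyclohexanediaminato]manganese chloride (5 mol %), 4-phenylpyridine N-oxide (25 mol %), aq. NaOCl (pH 11.3), CH2Cl2, 4 °C
Reagents that add atoms: sodium hypochlorite, [Na+].[O-]Cl
Why: Jacobsen epoxidation as in step 3, the (S,S)-catalyst setting both stereocenters of the cis-glycidate.

Step 10
Reactants: 13 methyl (2S,3S)-3-[4-(benzyloxy)phenyl]oxirane-2-carboxylate
Product: 14 (2S,3S)-3-[4-(benzyloxy)phenyl]oxirane-2-carbaldehyde (cis)
Conditions: iBu2AlH (1.05 equiv), CH2Cl2, −78 °C; MeOH, then aq. KNaC4H4O6; used crude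
Reagents that add atoms: none
Why: Partial ester reduction as in step 4, with the epoxide stereocenters untouched.

Step 11
Reactants: 7 (2,2-diphenyl-1,3-benzodioxol-4-yloxy)tri(propan-2-yloxy)titanium; 14 (2S,3S)-3-[4-(benzyloxy)phenyl]oxirane-2-carbaldehyde
Product: 16 (2R,3R,4R)-2-[4-(benzyloxy)phenyl]-7,8-(diphenylmethylenedioxy)chromane-3,4-diol, via titanium alkoxide of the epoxy alcohol 15 (not isolated)
Conditions: 7 (1.1 equiv, toluene stock solution), 14, toluene, −20 °C to rt, then 45 °C; aq. KNaC4H4O6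
Reagents that add atoms: none
Why: Proposed new method: the same titanium phenolate ortho-hydroxyalkylation and 6-endo epoxide-opening cascade as in step 6 (closest known reactions: ortho-hydroxyalkylation of metal phenolates with alpha-oxygenated aldehydes and Ti(OiPr)4-mediated C3 opening of 2,3-epoxy alcohols) should close ring F, with C3 retained from the epoxide, C2 set by inversion at the benzylic carbon and C4, here a final stereocenter, set by non-chelated Felkin–Anh addition anti to the epoxide C–O bond, which gives the all-cis diol.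

Step 12
Reactants: 10 (2R,3S,4S)-4-(benzylsulfanyl)-2-[3,4-bis(benzyloxy)phenyl]-7,8-(diphenylmethylenedioxy)chroman-3-ol; 16 (2R,3R,4R)-2-[4-(benzyloxy)phenyl]-7,8-(diphenylmethylenedioxy)chromane-3,4-diol
Product: 17 protected dimer: the (2R,3R)-2,3-cis-flavan-3-ol unit (3',4'-di-O-benzyl, 7,8-O-diphenylmethylene) bonded through C4 (4β, trans to its 3-OH) to C6 of the (2R,3R,4R)-flavan-3,4-diol unit (4'-O-benzyl, 7,8-O-diphenylmethylene)
Conditions: 16 (3 equiv), AgBF4 (2.5 equiv), THF, 0 °C, dark; aq. NaHCO3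
Reagents that add atoms: none
Why: Thiophilic activation of the C4 sulfide by the silver salt and Friedel–Crafts arylation by C6 of ring D (para to O1, ortho to the C7 oxygen); the nucleophile should approach the 2,3-cis flavan-4-yl cation trans to the axial 3-OH, which sets C4 of ring C as 4β, while the C4–OH of 16 is not addressed by the thiophile.

Step 13
Reactants: 17 protected dimer
Product: 18 (2R,3R,4S)-2-(3,4-dihydroxyphenyl)-4-[(2R,3R,4R)-3,4,7,8-tetrahydroxy-2-(4-hydroxyphenyl)chroman-6-yl]chromane-3,7,8-triol (target, CNP0174688.1)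
Conditions: H2 (1 atm), Pd(OH)2/C, THF–MeOH, rt
Reagents that add atoms: none
Why: Hydrogenolysis of the three benzyl ethers and two diphenylmethylene ketals under neutral conditions, under which the pyran C–O bonds and the benzylic C4–OH should survive and no stereocenter is touched.

Compound list
1 | pyrogallol | Oc1cccc(O)c1O | starting material
2 | 2,2-diphenyl-1,3-benzodioxol-4-ol | Oc1cccc2OC(c3ccccc3)(c3ccccc3)Oc12 | intermediate
3 | 3,4-bis(benzyloxy)benzaldehyde | O=Cc1ccc(OCc2ccccc2)c(OCc2ccccc2)c1 | starting material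
4 | methyl (2Z)-3-[3,4-bis(benzyloxy)phenyl]prop-2-enoate | COC(=O)/C=C\c1ccc(OCc2ccccc2)c(OCc2ccccc2)c1 | intermediate
5 | methyl (2S,3S)-3-[3,4-bis(benzyloxy)phenyl]oxirane-2-carboxylate | COC(=O)[C@H]1O[C@H]1c1ccc(OCc2ccccc2)c(OCc2ccccc2)c1 | intermediate
6 | (2S,3S)-3-[3,4-bis(benzyloxy)phenyl]oxirane-2-carbaldehyde | O=C[C@H]1O[C@H]1c1ccc(OCc2ccccc2)c(OCc2ccccc2)c1 | intermediate
7 | (2,2-diphenyl-1,3-benzodioxol-4-yloxy)tri(propan-2-yloxy)titanium | CC(C)O[Ti](OC(C)C)(OC(C)C)Oc1cccc2OC(c3ccccc3)(c3ccccc3)Oc12 | intermediate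
8 | {(R)-[(2S,3S)-3-[3,4-bis(benzyloxy)phenyl]oxiran-2-yl](4-hydroxy-2,2-diphenyl-1,3-benzodioxol-5-yl)methoxy}tri(propan-2-yloxy)titanium (cis-epoxide, anti adduct, drawn as the open titanium alkoxide) | Oc1c(ccc2OC(c3ccccc3)(c3ccccc3)Oc12)[C@@H](O[Ti](OC(C)C)(OC(C)C)OC(C)C)[C@H]1O[C@H]1c1ccc(OCc2ccccc2)c(OCc2ccccc2)c1 | intermediate (not isolated)
9 | (2R,3R,4R)-2-[3,4-bis(benzyloxy)phenyl]-7,8-(diphenylmethylenedioxy)chromane-3,4-diol | C(c1ccccc1)Oc1ccc(cc1OCc1ccccc1)[C@H]1Oc2c(ccc3OC(c4ccccc4)(c4ccccc4)Oc23)[C@@H](O)[C@H]1O | intermediate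
10 | (2R,3S,4S)-4-(benzylsulfanyl)-2-[3,4-bis(benzyloxy)phenyl]-7,8-(diphenylmethylenedioxy)chroman-3-ol | c1ccccc1CS[C@H]1c2ccc3OC(c4ccccc4)(c4ccccc4)Oc3c2O[C@H](c2ccc(OCc3ccccc3)c(OCc3ccccc3)c2)[C@@H]1O | intermediate
11 | 4-(benzyloxy)benzaldehyde | O=Cc1ccc(OCc2ccccc2)cc1 | starting material
12 | methyl (2Z)-3-[4-(benzyloxy)phenyl]prop-2-enoate | COC(=O)/C=C\c1ccc(OCc2ccccc2)cc1 | intermediate
13 | methyl (2S,3S)-3-[4-(benzyloxy)phenyl]oxirane-2-carboxylate | COC(=O)[C@H]1O[C@H]1c1ccc(OCc2ccccc2)cc1 | intermediate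
14 | (2S,3S)-3-[4-(benzyloxy)phenyl]oxirane-2-carbaldehyde | O=C[C@H]1O[C@H]1c1ccc(OCc2ccccc2)cc1 | intermediate
15 | {(R)-[(2S,3S)-3-[4-(benzyloxy)phenyl]oxiran-2-yl](4-hydroxy-2,2-diphenyl-1,3-benzodioxol-5-yl)methoxy}tri(propan-2-yloxy)titanium (cis-epoxide, anti adduct, drawn as the open titanium alkoxide) | Oc1c(ccc2OC(c3ccccc3)(c3ccccc3)Oc12)[C@@H](O[Ti](OC(C)C)(OC(C)C)OC(C)C)[C@H]1O[C@H]1c1ccc(OCc2ccccc2)cc1 | intermediate (not isolated)
16 | (2R,3R,4R)-2-[4-(benzyloxy)phenyl]-7,8-(diphenylmethylenedioxy)chromane-3,4-diol | C(c1ccccc1)Oc1ccc(cc1)[C@H]1Oc2c(ccc3OC(c4ccccc4)(c4ccccc4)Oc23)[C@@H](O)[C@H]1O | intermediate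
17 | protected dimer, 4β→6 linked, all stereocenters arranged as in 18 | C(c1ccccc1)Oc1ccc(cc1)[C@H]2Oc3c(cc([C@H]4c5ccc6OC(c7ccccc7)(c7ccccc7)Oc6c5O[C@H](c5ccc(OCc6ccccc6)c(OCc6ccccc6)c5)[C@@H]4O)c8OC(c9ccccc9)(c9ccccc9)Oc38)[C@@H](O)[C@H]2O | intermediate
18 | (2R,3R,4S)-2-(3,4-dihydroxyphenyl)-4-[(2R,3R,4R)-3,4,7,8-tetrahydroxy-2-(4-hydroxyphenyl)chroman-6-yl]chromane-3,7,8-triol | Oc1ccc([C@H]2Oc3c(cc([C@H]4c5ccc(O)c(O)c5O[C@H](c5ccc(O)c(O)c5)[C@@H]4O)c(O)c3O)[C@@H](O)[C@H]2O)cc1 | target

Total step count: 13. Longest linear sequence: 7 steps (2, 3, 4, 6, 7, 12, 13).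

Steps most likely to fail

Step 6. The cascade may stall after the C–C bond is formed. The epoxide of the titanium-bound adduct may also open through a benzylic cation, at C3 to a five-membered ring, or with isopropoxide, so that the configuration at C2 or the ring size is lost. The fallback makes the two bonds in separate steps by known reactions; it sets out from 2 and 6 and comes back at 9. Phenol 2 is brominated ortho to the hydroxyl group (Br2, tBuNH2, toluene, −78 °C) to 5-bromo-2,2-diphenyl-1,3-benzodioxol-4-ol F1. Deprotonation and bromine–lithium exchange (nBuLi, 2.1 equiv, THF, −78 °C) and addition of the aryllithium to 6 should give, after a cold acetic acid quench, the free epoxy diol (R)-{(2R,3S)-3-[3,4-bis(benzyloxy)phenyl]oxiran-2-yl}(4-hydroxy-2,2-diphenyl-1,3-benzodioxol-5-yl)methanol F2. A catalytic amount of camphorsulfonic acid in CH2Cl2 at −20 °C should then close ring C by the acid-mediated 6-endo opening of the benzylic epoxide by the phenol, as used for flavan-3-ols, to give 9.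

Step 11. The same failures as in step 6 may occur. In addition, facial control in the aldehyde addition may be lost, which matters here because C4 of ring F is a final stereocenter. The fallback sets out from 2 and 14 and comes back at 16. Phenol 2 is brominated as above to 5-bromo-2,2-diphenyl-1,3-benzodioxol-4-ol F3 (the same compound as F1), which is lithiated (nBuLi, 2.1 equiv, THF, −78 °C) and added to 14 to give the free epoxy diol (R)-{(2R,3S)-3-[4-(benzyloxy)phenyl]oxiran-2-yl}(4-hydroxy-2,2-diphenyl-1,3-benzodioxol-5-yl)methanol F4. Aryllithium additions to cis-epoxy aldehydes should favor the anti (Felkin–Anh) carbinol, and any C4 epimer can be removed by chromatography at this stage. Camphorsulfonic acid (cat.) in CH2Cl2 at −20 °C should then close ring F to 16.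

Step 12. The fully O-alkylated ring D is only moderately nucleophilic, so the cation may instead alkylate the free diol oxygens of 16, attack C5, or be consumed by self-condensation of 10. The fallback is a union without protecting groups, in which the free 7-OH of ring D raises the reactivity of its ortho carbon C6; it sets out from 9 and 16 and comes back at 18. Hydrogenolysis of 9 (H2, Pd(OH)2/C, THF–MeOH) should give (2R,3R,4R)-2-(3,4-dihydroxyphenyl)chromane-3,4,7,8-tetrol (melacacidin) F5. Thiolysis (BnSH, AcOH, 80 °C) should convert it to (2R,3S,4S)-4-(benzylsulfanyl)-2-(3,4-dihydroxyphenyl)chromane-3,7,8-triol F6. Hydrogenolysis of 16 under the same conditions should give (2R,3R,4R)-2-(4-hydroxyphenyl)chromane-3,4,7,8-tetrol (teracacidin) F7. Treatment of F6 with an excess of F7 and AgBF4 in THF at 0 °C should then give 18 directly.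

Further compounds
F1 | step 6 | 5-bromo-2,2-diphenyl-1,3-benzodioxol-4-ol | Oc1c(Br)ccc2OC(c3ccccc3)(c3ccccc3)Oc12
F2 | step 6 | (R)-{(2R,3S)-3-[3,4-bis(benzyloxy)phenyl]oxiran-2-yl}(4-hydroxy-2,2-diphenyl-1,3-benzodioxol-5-yl)methanol | Oc1c(ccc2OC(c3ccccc3)(c3ccccc3)Oc12)[C@@H](O)[C@H]1O[C@H]1c1ccc(OCc2ccccc2)c(OCc2ccccc2)c1
F3 | step 11 | 5-bromo-2,2-diphenyl-1,3-benzodioxol-4-ol (identical with F1) | Oc1c(Br)ccc2OC(c3ccccc3)(c3ccccc3)Oc12
F4 | step 11 | (R)-{(2R,3S)-3-[4-(benzyloxy)phenyl]oxiran-2-yl}(4-hydroxy-2,2-diphenyl-1,3-benzodioxol-5-yl)methanol | Oc1c(ccc2OC(c3ccccc3)(c3ccccc3)Oc12)[C@@H](O)[C@H]1O[C@H]1c1ccc(OCc2ccccc2)cc1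
F5 | step 12 | (2R,3R,4R)-2-(3,4-dihydroxyphenyl)chromane-3,4,7,8-tetrol (melacacidin) | Oc1ccc(cc1O)[C@H]1Oc2c(ccc(O)c2O)[C@@H](O)[C@H]1O
F6 | step 12 | (2R,3S,4S)-4-(benzylsulfanyl)-2-(3,4-dihydroxyphenyl)chromane-3,7,8-triol | c1ccccc1CS[C@H]1c2ccc(O)c(O)c2O[C@H](c2ccc(O)c(O)c2)[C@@H]1O
F7 | step 12 | (2R,3R,4R)-2-(4-hydroxyphenyl)chromane-3,4,7,8-tetrol (teracacidin) | Oc1ccc(cc1)[C@H]1Oc2c(ccc(O)c2O)[C@@H](O)[C@H]1O
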